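**Stereochemistry note:** Naamine C has no stereocentres, so it is achiral and "the single enantiomer" does not apply. Nothing needs to be set or preserved.

**Assumptions (one line each):**
- 4,5-Dibromo-2-nitro-1H-imidazole and 2-hydroxy-3,4-dimethoxybenzaldehyde are treated as purchasable.
- C5–Br of a 4,5-dibromo-1-methylimidazole is more reactive than C4–Br toward Pd(0).

## Retrosynthetic overview
1. The last step is a single hydrogenation that converts the 2-NO2 group to NH2 and removes the O-benzyl group (12 ← 11).
2. The two benzyl groups come from two sequential Negishi couplings on 4,5-dibromo-1-methyl-2-nitroimidazole (3). The 2-nitro group is the masked 2-amino group. C5 is coupled first with the hindered phenol-protected benzylzinc, then C4 with 4-methoxybenzylzinc.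
3. The benzylzinc reagent comes from aldehyde 4 by O-benzylation, reduction and chlorination.
4. No ring is constructed. The imidazole and both arenes come from purchased materials.

## Route

**Step 1**
Reactants: 1 (4,5-dibromo-2-nitro-1H-imidazole); 2 (iodomethane)
Product: 3 (4,5-dibromo-1-methyl-2-nitro-1H-imidazole)
Conditions: MeI, K2CO3, DMF, 0 °C to rt
Reagents that add atoms: MeI, CI
Why: N-Alkylation of the acidic imidazole NH. The substrate is symmetric, so only one N-methyl regioisomer is possible.

**Step 2**
Reactants: 4 (2-hydroxy-3,4-dimethoxybenzaldehyde); 5 (benzyl bromide)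
Product: 6 (2-(benzyloxy)-3,4-dimethoxybenzaldehyde)
Conditions: BnBr, K2CO3, DMF, rt
Reagents that add atoms: BnBr, BrCc1ccccc1
Why: Williamson O-benzylation masks the phenol so the benzylzinc can form later, and the benzyl ether is cleaved in the final hydrogenation.

**Step 3**
Reactants: 6
Product: 7 ([2-(benzyloxy)-3,4-dimethoxyphenyl]methanol)
Conditions: NaBH4, MeOH, 0 °C
Reagents that add atoms: none
Why: Chemoselective hydride reduction of the aldehyde to the benzylic alcohol.

**Step 4**
Reactants: 7
Product: 8 (2-(benzyloxy)-1-(chloromethyl)-3,4-dimethoxybenzene)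
Conditions: SOCl2, CH2Cl2, 0 °C, 30 min; concentrate and use crude immediately
Reagents that add atoms: thionyl chloride, O=S(Cl)Cl
Why: Conversion of the benzylic alcohol to the chloride (SNi/SN2) gives the precursor for Zn insertion. It is used crude because this electron-rich benzyl chloride is labile.

**Step 5**
Reactants: 8; 3
Product: 9 (5-[2-(benzyloxy)-3,4-dimethoxybenzyl]-4-bromo-1-methyl-2-nitro-1H-imidazole)
Conditions: (a) Zn dust, LiCl, TMSCl (cat.), THF, 25 °C, to form the benzylzinc chloride in situ; (b) add 3, Pd(PPh3)4 (5 mol%), THF, 50 °C
Reagents that add atoms: none (Zn and LiCl are not retained)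
Why: Negishi coupling. Oxidative addition occurs preferentially at C5–Br, the position adjacent to N1, so only one bromide is replaced (about 1.2 equiv of benzylzinc).

**Step 6**
Reactants: 9; 10 (4-methoxybenzyl chloride)
Product: 11 (5-[2-(benzyloxy)-3,4-dimethoxybenzyl]-4-(4-methoxybenzyl)-1-methyl-2-nitro-1H-imidazole)
Conditions: (a) Zn dust, LiCl, THF, 25 °C, to form 4-MeOC6H4CH2ZnCl; (b) add 9, PdCl2(dppf) (5 mol%), THF, 65 °C
Reagents that add atoms: none (the 4-methoxybenzyl group enters as reactant 10)
Why: A second Negishi coupling at the remaining C4–Br installs the 4-methoxybenzyl group. A more active, more forcing catalyst system is needed because C4–Br is less reactive.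

**Step 7**
Reactants: 11
Product: 12 (Naamine C)
Conditions: H2 (1 atm), 10% Pd/C, MeOH, 1 equiv HCl, rt; then aq. NaHCO3 workup
Reagents that add atoms: none (H2 adds only hydrogen; HCl is removed in the workup)
Why: Catalytic hydrogenation reduces the 2-nitro group to the 2-amino group (through nitroso and hydroxylamine) and hydrogenolyses the O-benzyl ether in one operation. The aryl methyl ethers and the imidazole survive, and the acid prevents the basic product from poisoning the catalyst.

**Check of the final structure:** 12 is a 2-amino-1-methylimidazole with 4-methoxybenzyl at C4 and 2-hydroxy-3,4-dimethoxybenzyl at C5 (next to N-Me). This matches the target SMILES.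

## Compound list
1 | 4,5-dibromo-2-nitro-1H-imidazole | O=[N+]([O-])c1nc(Br)c(Br)[nH]1 | starting material
2 | iodomethane | CI | starting material
3 | 4,5-dibromo-1-methyl-2-nitro-1H-imidazole | Cn1c(Br)c(Br)nc1[N+](=O)[O-] | intermediate
4 | 2-hydroxy-3,4-dimethoxybenzaldehyde | O=Cc1ccc(OC)c(OC)c1O | starting material
5 | benzyl bromide | BrCc1ccccc1 | starting material
6 | 2-(benzyloxy)-3,4-dimethoxybenzaldehyde | O=Cc1ccc(OC)c(OC)c1OCc1ccccc1 | intermediate
7 | [2-(benzyloxy)-3,4-dimethoxyphenyl]methanol | OCc1ccc(OC)c(OC)c1OCc1ccccc1 | intermediate
8 | 2-(benzyloxy)-1-(chloromethyl)-3,4-dimethoxybenzene | ClCc1ccc(OC)c(OC)c1OCc1ccccc1 | intermediate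
9 | 5-[2-(benzyloxy)-3,4-dimethoxybenzyl]-4-bromo-1-methyl-2-nitroimidazole | Cn1c(Cc2ccc(OC)c(OC)c2OCc2ccccc2)c(Br)nc1[N+](=O)[O-] | intermediate
10 | 4-methoxybenzyl chloride | COc1ccc(CCl)cc1 | starting material
11 | 5-[2-(benzyloxy)-3,4-dimethoxybenzyl]-4-(4-methoxybenzyl)-1-methyl-2-nitroimidazole | COc1ccc(Cc2nc([N+](=O)[O-])n(C)c2Cc2ccc(OC)c(OC)c2OCc2ccccc2)cc1 | intermediate
12 | Naamine C (achiral, no stereocentres) | COc1ccc(Cc2nc(N)n(C)c2Cc2ccc(OC)c(OC)c2O)cc1 | target

## Totals
- **Total steps:** 7.
- **Longest linear sequence:** 6 steps (4 → 6 → 7 → 8 → 9 → 11 → 12). The other branch is 1 → 3, which joins at step 5.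

## Three steps most likely to fail
1. **Step 5 (C5-selective Negishi on the 2-nitroimidazole).**
   - Risks: the benzylzinc could attack the nitro group or displace nitrite at C2 by SNAr, or give C4/C5 mixtures.
   - Fallback: change the strategy to build the 2-aminoimidazole by condensation. Condense N-methyl α-aminoketone PMP-CH2-C(=O)-CH(NHMe)-CH2Ar′ with cyanamide, which fixes the regiochemistry by construction.
2. **Step 4 (benzyl chloride 8 and its zinc insertion).**
   - Risk: the electron-rich 2,3,4-trialkoxybenzyl chloride self-alkylates or hydrolyses, and the benzylzinc may homocouple.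
   - Fallback: drop the benzylmetal strategy and deprotonate or metalate C5 of a 4-(4-methoxybenzyl)imidazole. Add aldehyde 6 to the C5 anion, then deoxygenate the diaryl carbinol with Et3SiH/TFA.
3. **Step 7 (one-pot nitro reduction and debenzylation of a hindered 2-nitroimidazole).**
   - Risk: the reaction stalls at the hydroxylamine stage or the catalyst is poisoned, giving partial reduction.
   - Fallback: separate the two operations. Reduce the nitro group chemically (Na2S2O4 or TiCl3), then cleave the benzyl ether by acid-mediated debenzylation (TFA/pentamethylbenzene). A further option is to bring in the nitrogen as a 2-azide in place of the nitro group and reduce it by Staudinger reaction.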